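**Retrosynthetic overview**

- Target ⇐ (Z)-hydroxy acid (acetylation) ⇐ B-alkyl Suzuki coupling of a vinyl-substituted hydrindene acid with (Z)-3-iodo-2-methylprop-2-en-1-ol; the carboxyl-bearing centre is corrected just before by kinetic protonation.
- Vinyl acid ⇐ lactone-bridged hydrindene (selenolate opening, selenoxide elimination); its cyclohexene ring ⇐ McMurry coupling of a cyclopentanone with a pendant aldehyde.
- Key step: that cyclopentanone, with both quaternary carbons joined, ⇐ 1-alkenylcyclobutanol + acrolein by a conjugate-addition-triggered 1,2-shift (cyclobutane to cyclopentanone ring expansion).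
- Alkenylcyclobutanol ⇐ lactone-fused cyclobutanone + vinyl Grignard; cyclobutanone ⇐ [2+2] photocycloaddition of anhydromevalonolactone with ketene diethyl acetal, then resolution.
- Ring order: δ-lactone (bought, temporary) → cyclobutane → cyclopentane (by ring expansion) → cyclohexene.

Assumption: the five small starting materials are purchased as such, and the absolute configuration of the resolved cyclobutanone is confirmed (X-ray or CD) before it is carried on.

**Route**

Step 1
Reactants: 1 4-methyl-5,6-dihydro-2H-pyran-2-one; 2 1,1-diethoxyethene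
Product: 4 rac-(1R,6R)-6-methyl-3-oxabicyclo[4.2.0]octane-2,7-dione, via diethyl ketal 3 (not isolated)
Conditions: hν (254 nm, quartz), 2 (6 equiv), MeCN, 0 °C; then 1 M HCl, THF, 25 °C
Reagents that add atoms: water (O)
Why: Enone–alkene [2+2] photocycloaddition in which the electron-rich ketene acetal adds head-to-tail (acetal carbon to the methyl-bearing β-carbon) and the cyclobutane ends cis-fused to the lactone (any trans adduct epimerises at the lactone α-carbon during the acidic ketal hydrolysis), so the quaternary centre and ring fusion are set in the relative sense only (racemate).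

Step 2
Reactants: 4 rac-(1R,6R)-6-methyl-3-oxabicyclo[4.2.0]octane-2,7-dione
Product: 5 (1R,6R)-6-methyl-3-oxabicyclo[4.2.0]octane-2,7-dione
Conditions: preparative SFC on an amylose tris(3,5-dimethylphenylcarbamate) phase, CO2–MeOH
Reagents that add atoms: none
Why: Resolution of the racemate by chromatography on a chiral stationary phase gives the enantiomer whose quaternary carbon becomes C1 of the target; that centre cannot epimerise afterwards.

Step 3
Reactants: 5 (1R,6R)-6-methyl-3-oxabicyclo[4.2.0]octane-2,7-dione; 6 2-bromo-3-methylbut-2-ene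
Product: 8 (1R,6R,7S)-7-hydroxy-6-methyl-7-(3-methylbut-2-en-2-yl)-3-oxabicyclo[4.2.0]octan-2-one, via Grignard reagent 7 (not isolated)
Conditions: 6, Mg, THF, 65 °C; then 5, LaCl3·2LiCl (0.3 equiv), THF, −78 → −40 °C; aq. NH4Cl
Reagents that add atoms: none
Why: Lanthanum-promoted Grignard 1,2-addition to the strained cyclobutanone (far more electrophilic than the lactone), the nucleophile entering on the convex face of the cis-fused bicycle, anti to the lactone ring, so the carbinol carbon is 7S with the alkenyl group cis to the angular methyl.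

Step 4
Reactants: 8 (1R,6R,7S)-7-hydroxy-6-methyl-7-(3-methylbut-2-en-2-yl)-3-oxabicyclo[4.2.0]octan-2-one; 9 acrolein
Product: 12 4-[(4aR,5R,7aR)-4a,5-dimethyl-1,6-dioxooctahydrocyclopenta[c]pyran-5-yl]-4-methylpentanal, via aluminum alkoxide 10 (not isolated), via aluminum enolate 11 (not isolated)
Conditions: Me2AlCl (2.2 equiv), CH2Cl2, −78 °C; 9 (3 equiv), −78 °C, 1 h; cold 1 M HCl
Reagents that add atoms: none
Why: Proposed new method: Me2AlCl makes aluminum alkoxide 10 and activates acrolein, the tetrasubstituted alkene attacks the enal β-carbon through its exposed CMe2 terminus, and the β-oxido tertiary cation is trapped at once by 1,2-shift of the more substituted cyclobutane carbon (strain-releasing ring expansion to the cyclopentanone, retention at the migrating quaternary carbon), allylic 1,3-strain holding the C–O bond in the alkene plane so that the migrating carbon bonds anti to the electrophile on the face that places the new methyl cis to the old one (5R), after which enolate 11 is protonated on work-up; the closest known reaction types are the Prins–pinacol and halogenative semipinacol ring expansions of 1-alkenylcyclobutanols and the Me2AlCl-promoted ene-type additions of alkenes to acrolein.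

Step 5
Reactants: 12 4-[(4aR,5R,7aR)-4a,5-dimethyl-1,6-dioxooctahydrocyclopenta[c]pyran-5-yl]-4-methylpentanal
Product: 13 δ-lactone of (1R,2R,7aS)-1-(2-hydroxyethyl)-1,7,7,7a-tetramethyl-2,3,5,6,7,7a-hexahydro-1H-indene-2-carboxylic acid
Conditions: TiCl3(DME)1.5, Zn–Cu couple, DME, 85 °C, syringe-pump addition of 12 over 30 h
Reagents that add atoms: none
Why: Intramolecular McMurry carbonyl coupling on low-valent titanium joins the ketone carbon to the aldehyde carbon, so the cyclohexene double bond is placed regiospecifically at the ring fusion; no stereocentre is created and the quaternary centres cannot epimerise.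

Step 6
Reactants: 13 δ-lactone of (1R,2R,7aS)-1-(2-hydroxyethyl)-1,7,7,7a-tetramethyl-2,3,5,6,7,7a-hexahydro-1H-indene-2-carboxylic acid
Product: 16 (1R,2R,7aS)-1-ethenyl-1,7,7,7a-tetramethyl-2,3,5,6,7,7a-hexahydro-1H-indene-2-carboxylic acid, via selenide carboxylate 14 (not isolated), via selenoxide 15 (not isolated)
Conditions: PhSeNa [from (PhSe)2, Na, THF], DMF, 110 °C; then NaIO4, NaHCO3, THF–MeOH–H2O, 25 → 60 °C; 1 M HCl
Reagents that add atoms: none
Why: SN2 cleavage of the lactone at its primary O–CH2 carbon by the soft selenolate (Liotta lactone opening), then oxidation to the selenoxide and syn-elimination, unmasks the vinyl group and the free acid; the stereocentres are untouched, so the carboxyl is still cis to the vinyl group.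

Step 7
Reactants: 16 (1R,2R,7aS)-1-ethenyl-1,7,7,7a-tetramethyl-2,3,5,6,7,7a-hexahydro-1H-indene-2-carboxylic acid
Product: 18 (1R,2S,7aS)-1-ethenyl-1,7,7,7a-tetramethyl-2,3,5,6,7,7a-hexahydro-1H-indene-2-carboxylic acid, via dilithium enediolate 17 (not isolated)
Conditions: LDA (2.3 equiv), THF–DMPU, 0 → 40 °C; then AcOH (excess), THF, −78 °C
Reagents that add atoms: none
Why: Kinetic protonation of the carboxylic acid dianion: the planar enediolate carbon is protonated from the face opposite the angular 7a-methyl and the 1-methyl (as at C16 of 17-oxo steroids), which turns the carboxyl cis to both methyl groups (2S).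

Step 8
Reactants: 19 prop-2-yn-1-ol
Product: 21 (Z)-3-iodo-2-methylprop-2-en-1-ol, via alkenylmagnesium chelate 20 (not isolated)
Conditions: MeMgBr (2.3 equiv), CuI (10 mol %), Et2O, −10 → 25 °C; then I2, −40 → 0 °C; aq. NH4Cl
Reagents that add atoms: methylmagnesium bromide (C[Mg]Br); iodine (II)
Why: Copper-catalysed anti-carbomagnesiation of the propargylic alkoxide (Duboudin–Jousseaume) puts methyl on C2 and magnesium on C3 cis to the CH2O group in chelate 20, and iodinolysis with retention gives the Z-iodoalkene.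

Step 9
Reactants: 18 (1R,2S,7aS)-1-ethenyl-1,7,7,7a-tetramethyl-2,3,5,6,7,7a-hexahydro-1H-indene-2-carboxylic acid; 21 (Z)-3-iodo-2-methylprop-2-en-1-ol
Product: 23 (1R,2S,7aS)-1-[(3Z)-5-hydroxy-4-methylpent-3-en-1-yl]-1,7,7,7a-tetramethyl-2,3,5,6,7,7a-hexahydro-1H-indene-2-carboxylic acid, via alkylborane 22 (not isolated)
Conditions: 9-BBN (3 equiv), THF, 25 °C; then 21, PdCl2(dppf) (5 mol %), AsPh3, aq. K3PO4, DMF, 25 °C; 1 M HCl
Reagents that add atoms: none
Why: 9-BBN hydroborates only the monosubstituted vinyl group (anti-Markovnikov), and B-alkyl Suzuki–Miyaura coupling joins the primary alkylborane to the iodoalkene with retention of its Z geometry; the carboxylate α-centre is not enolised by aqueous phosphate.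

Step 10
Reactants: 23 (1R,2S,7aS)-1-[(3Z)-5-hydroxy-4-methylpent-3-en-1-yl]-1,7,7,7a-tetramethyl-2,3,5,6,7,7a-hexahydro-1H-indene-2-carboxylic acid
Product: 25 (1R,2S,7aS)-1-[(3Z)-5-acetoxy-4-methylpent-3-en-1-yl]-1,7,7,7a-tetramethyl-2,3,5,6,7,7a-hexahydro-1H-indene-2-carboxylic acid, via mixed anhydride 24 (not isolated)
Conditions: Ac2O (3 equiv), pyridine, DMAP (cat.), CH2Cl2, 0 → 25 °C; then H2O–THF–pyridine, 25 °C
Reagents that add atoms: acetic anhydride (CC(=O)OC(C)=O)
Why: DMAP-catalysed acetylation of the primary allylic alcohol (nucleophilic acyl substitution); the mixed anhydride 24 formed at the acid is hydrolysed selectively by aqueous pyridine, and no stereocentre is affected.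

**Compound list**

1 | 4-methyl-5,6-dihydro-2H-pyran-2-one | CC1=CC(=O)OCC1 | starting material
2 | 1,1-diethoxyethene | C=C(OCC)OCC | starting material
3 | rac-(1R,6R)-7,7-diethoxy-6-methyl-3-oxabicyclo[4.2.0]octan-2-one (cis-fused; racemate, one enantiomer drawn) | O=C1OCC[C@@]2(C)C(OCC)(OCC)C[C@@H]12 | intermediate
4 | rac-(1R,6R)-6-methyl-3-oxabicyclo[4.2.0]octane-2,7-dione (cis-fused; racemate, one enantiomer drawn) | O=C1OCC[C@@]2(C)C(=O)C[C@@H]12 | intermediate
5 | (1R,6R)-6-methyl-3-oxabicyclo[4.2.0]octane-2,7-dione | O=C1OCC[C@@]2(C)C(=O)C[C@@H]12 | intermediate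
6 | 2-bromo-3-methylbut-2-ene | CC(C)=C(C)Br | starting material
7 | (3-methylbut-2-en-2-yl)magnesium bromide | CC(C)=C(C)[Mg]Br | intermediate
8 | (1R,6R,7S)-7-hydroxy-6-methyl-7-(3-methylbut-2-en-2-yl)-3-oxabicyclo[4.2.0]octan-2-one | O=C1OCC[C@@]2(C)[C@](O)(C(C)=C(C)C)C[C@@H]12 | intermediate
9 | acrolein (prop-2-enal) | C=CC=O | starting material
10 | chloro(methyl)aluminum alkoxide of 8 | O=C1OCC[C@@]2(C)[C@](O[Al](C)Cl)(C(C)=C(C)C)C[C@@H]12 | intermediate
11 | chloro(methyl)aluminum enolate of 12 (enolate geometry not defined) | O=C1OCC[C@@]2(C)[C@@](C)(C(C)(C)CC=CO[Al](C)Cl)C(=O)C[C@@H]12 | intermediate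
12 | 4-[(4aR,5R,7aR)-4a,5-dimethyl-1,6-dioxooctahydrocyclopenta[c]pyran-5-yl]-4-methylpentanal | O=C1OCC[C@@]2(C)[C@@](C)(C(C)(C)CCC=O)C(=O)C[C@@H]12 | intermediate
13 | δ-lactone of (1R,2R,7aS)-1-(2-hydroxyethyl)-1,7,7,7a-tetramethyl-2,3,5,6,7,7a-hexahydro-1H-indene-2-carboxylic acid | O=C1OCC[C@@]2(C)[C@@]3(C)C(C)(C)CCC=C3C[C@@H]12 | intermediate
14 | sodium (1R,2R,7aS)-1,7,7,7a-tetramethyl-1-[2-(phenylselanyl)ethyl]-2,3,5,6,7,7a-hexahydro-1H-indene-2-carboxylate | c1ccccc1[Se]CC[C@]1(C)[C@H](C([O-])=O)CC2=CCCC(C)(C)[C@@]21C.[Na+] | intermediate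
15 | selenoxide of 14 (selenium configuration not defined) | O=[Se](CC[C@]1(C)[C@H](C([O-])=O)CC2=CCCC(C)(C)[C@@]21C)c1ccccc1.[Na+] | intermediate
16 | (1R,2R,7aS)-1-ethenyl-1,7,7,7a-tetramethyl-2,3,5,6,7,7a-hexahydro-1H-indene-2-carboxylic acid | C=C[C@]1(C)[C@H](C(=O)O)CC2=CCCC(C)(C)[C@@]21C | intermediate
17 | dilithium enediolate of 16 | C=C[C@]1(C)C(=C([O-])[O-])CC2=CCCC(C)(C)[C@@]21C.[Li+].[Li+] | intermediate
18 | (1R,2S,7aS)-1-ethenyl-1,7,7,7a-tetramethyl-2,3,5,6,7,7a-hexahydro-1H-indene-2-carboxylic acid | C=C[C@]1(C)[C@@H](C(=O)O)CC2=CCCC(C)(C)[C@@]21C | intermediate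
19 | prop-2-yn-1-ol | C#CCO | starting material
20 | (Z)-alkenylmagnesium chelate from 19 (bromomagnesium (Z)-3-(bromomagnesio)-2-methylprop-2-en-1-olate) | Br[Mg]/C=C(/C)CO[Mg]Br | intermediate
21 | (Z)-3-iodo-2-methylprop-2-en-1-ol | I/C=C(/C)CO | intermediate
22 | B-alkyl-9-BBN from 18 (acid held as its 9-BBN acyloxyborane) | C(CB1C2CCCC1CCC2)[C@]3(C)[C@@H](C(=O)OB4C5CCCC4CCC5)CC6=CCCC(C)(C)[C@@]63C | intermediate
23 | (1R,2S,7aS)-1-[(3Z)-5-hydroxy-4-methylpent-3-en-1-yl]-1,7,7,7a-tetramethyl-2,3,5,6,7,7a-hexahydro-1H-indene-2-carboxylic acid | OC/C(C)=C\CC[C@]1(C)[C@@H](C(=O)O)CC2=CCCC(C)(C)[C@@]21C | intermediate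
24 | acetic mixed anhydride of 25 | CC(=O)OC/C(C)=C\CC[C@]1(C)[C@@H](C(=O)OC(C)=O)CC2=CCCC(C)(C)[C@@]21C | intermediate
25 | (1R,2S,7aS)-1-[(3Z)-5-acetoxy-4-methylpent-3-en-1-yl]-1,7,7,7a-tetramethyl-2,3,5,6,7,7a-hexahydro-1H-indene-2-carboxylic acid (CNP0289983.1) | CC(=O)OC/C(C)=C\CC[C@]1(C)[C@@H](C(=O)O)CC2=CCCC(C)(C)[C@@]21C | target

**Step count and risks**

Total step count: 10 (nine on the main line plus the one-step preparation of iodoalkene 21). Longest linear sequence: 9 steps (steps 1 to 7, 9 and 10).

The three steps most likely to fail: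

Step 4, the proposed new ring expansion. The zwitterion may collapse by ene-type proton loss, or enolate 11 may add to the newly formed ketone. The fallback uses known chemistry and sets out from alcohol 8. N-Bromosuccinimide (CH2Cl2, propylene oxide, 0 °C) triggers the established halogenative semipinacol ring expansion to the tertiary bromo ketone F1, with the same facial course. Giese addition of the derived tertiary radical to acrolein 9 (Bu3SnH, AIBN, benzene, 80 °C, slow addition) then gives keto aldehyde 12, where the route is rejoined.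

Step 5, the McMurry ring closure. The ketone is flanked by a quaternary carbon and the lactone may be attacked by low-valent titanium. The fallback sets out from keto aldehyde 12. SmI2 (THF, t-BuOH, 25 °C) gives the ketyl pinacol product, cis-diol F2. 1,1'-Thiocarbonyldiimidazole (toluene, 110 °C) converts it into the cyclic thionocarbonate F3. Corey–Winter olefination with P(OMe)3 (110 °C) delivers lactone 13, where the route is rejoined.

Step 7, the kinetic protonation. The α-hydrogen sits on the hindered face, so dianion formation may be slow, and the facial preference is argued by analogy only. The fallback replaces kinetic by thermodynamic control and sets out from acid 16. TMSCHN2 (MeOH–toluene) gives the methyl ester F4. NaOMe in MeOH at reflux equilibrates it to the 2S methyl ester F5, expected to be the more stable epimer as for 16-substituted 17-oxo steroids; the minor epimer is separated and recycled. LiOH (THF–MeOH–H2O, 50 °C) then gives acid 18, where the route is rejoined.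

**Further compounds**

F1 | step 4 | (4aR,5R,7aR)-5-(2-bromopropan-2-yl)-4a,5-dimethylhexahydrocyclopenta[c]pyran-1,6-dione | O=C1OCC[C@@]2(C)[C@@](C)(C(C)(C)Br)C(=O)C[C@@H]12
F2 | step 5 | δ-lactone of (1R,2R,7aR)-3a,4-dihydroxy-1-(2-hydroxyethyl)-1,7,7,7a-tetramethyloctahydro-1H-indene-2-carboxylic acid (cis-3a,4-diol, configuration at the two carbinol carbons not assigned) | O=C1OCC[C@@]2(C)[C@@]3(C)C(C)(C)CCC(O)C3(O)C[C@@H]12
F3 | step 5 | cyclic 3a,4-thionocarbonate of F2 | O=C1OCC[C@@]2(C)[C@@]3(C)C(C)(C)CCC4OC(=S)OC34C[C@@H]12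
F4 | step 7 | methyl (1R,2R,7aS)-1-ethenyl-1,7,7,7a-tetramethyl-2,3,5,6,7,7a-hexahydro-1H-indene-2-carboxylate | C=C[C@]1(C)[C@H](C(=O)OC)CC2=CCCC(C)(C)[C@@]21C
F5 | step 7 | methyl (1R,2S,7aS)-1-ethenyl-1,7,7,7a-tetramethyl-2,3,5,6,7,7a-hexahydro-1H-indene-2-carboxylate | C=C[C@]1(C)[C@@H](C(=O)OC)CC2=CCCC(C)(C)[C@@]21C
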